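**Retrosynthetic overview**
1. No ring is built. Both rings of the naphthazarin core and the C1' carbinol centre (R) come intact from shikonin 1, and the acyl stereocentre comes from (R)-2-methylbutanoic acid 2. The side chain is numbered C1' (carbinol carbon) to C4' (CMe2 carbon).
2. Ester C–O bond: 1 + 2 give ester 3 by acyl transfer to the side-chain hydroxyl, with both stereocentres untouched.
3. Key C–O bond: the prenyl alkene of 3 is hydroxylated at C4' with shift of the double bond to C2'=C3' (E), through hydroxy selenide 4, to give target 5.

Assumption: shikonin 1 (pigment from Lithospermum root extract or cell culture, sold in gram lots, ee confirmed by chiral HPLC before use) and (R)-2-methylbutanoic acid 2 are bought as catalogue compounds.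

**Route**

Step 1
Reactants: 1 shikonin (5,8-dihydroxy-2-[(1R)-1-hydroxy-4-methylpent-3-en-1-yl]naphthalene-1,4-dione); 2 (2R)-2-methylbutanoic acid
Product: 3 (1R)-1-(5,8-dihydroxy-1,4-dioxo-1,4-dihydronaphthalen-2-yl)-4-methylpent-3-en-1-yl (2R)-2-methylbutanoate
Conditions: 2 (1.5 equiv), N,N'-dicyclohexylcarbodiimide (1.6 equiv), 4-(dimethylamino)pyridine (0.1 equiv), CH2Cl2, 0 °C to 20 °C, 3 h, Ar, dark
Reagents that add atoms: none
Why: Steglich esterification acylates only the secondary side-chain hydroxyl because both phenols are tied up in hydrogen bonds to the quinone carbonyls, and no bond at either stereocentre is broken, so C1' stays R and the α-centre of the acid stays R (low temperature and little 4-(dimethylamino)pyridine keep ketene formation out).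

Step 2
Reactants: 3 (1R)-1-(5,8-dihydroxy-1,4-dioxo-1,4-dihydronaphthalen-2-yl)-4-methylpent-3-en-1-yl (2R)-2-methylbutanoate
Product: 5 (1R,2E)-1-(5,8-dihydroxy-1,4-dioxo-1,4-dihydronaphthalen-2-yl)-4-hydroxy-4-methylpent-2-en-1-yl (2R)-2-methylbutanoate, via hydroxy selenide 4 (not isolated)
Conditions: (PhSe)2 (10 mol%), N-fluoro-2,4,6-trimethylpyridinium trifluoromethanesulfonate (1.3 equiv), MeCN/H2O 5:1, 20 °C, 6 h, dark, polypropylene flask
Reagents that add atoms: water, O
Why: Proposed new method: a dark, N–F-driven, diselenide-catalysed hydroxylation with 1,3-transposition that uses water as the oxygen nucleophile: the N-fluoropyridinium salt turns (PhSe)2 into a PhSe+ equivalent (divalent selenium) that forms a seleniranium ion only on the electron-rich trisubstituted alkene (the quinone C=C is too electron-poor), water opens it at the tertiary C4' (Markovnikov, anti) to give 4 and so makes the new C–O bond, a second N–F oxidation takes the selenide to tetravalent selenium (fluoroselenonium, hydrolysed to the selenoxide), and syn-elimination can only take a C2' hydrogen because C4' has none, which gives the E-alkene and returns PhSeOH/PhSeF to the cycle; no selenol or selenolate is ever present, so the quinone is neither reduced nor attacked, and neither stereocentre is touched (the C3' centre of 4 is destroyed again, so both epimers converge); the closest known reaction types are selenium-π-acid catalysed oxidative allylic amination and acyloxylation of simple alkenes and the stoichiometric hydroxyselenation–selenoxide elimination, neither shown with water as nucleophile on a quinone-bearing prenyl chain.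

**Compound list**

1 | shikonin, 5,8-dihydroxy-2-[(1R)-1-hydroxy-4-methylpent-3-en-1-yl]naphthalene-1,4-dione | O[C@H](CC=C(C)C)C1=CC(=O)c2c(O)ccc(O)c2C1=O | starting material
2 | (2R)-2-methylbutanoic acid | CC[C@@H](C)C(=O)O | starting material
3 | (1R)-1-(5,8-dihydroxy-1,4-dioxo-1,4-dihydronaphthalen-2-yl)-4-methylpent-3-en-1-yl (2R)-2-methylbutanoate | CC[C@@H](C)C(=O)O[C@H](CC=C(C)C)C1=CC(=O)c2c(O)ccc(O)c2C1=O | intermediate
4 | hydroxy selenide, (1R)-1-(5,8-dihydroxy-1,4-dioxo-1,4-dihydronaphthalen-2-yl)-4-hydroxy-4-methyl-3-(phenylselanyl)pentyl (2R)-2-methylbutanoate, both epimers at C3' | CC[C@@H](C)C(=O)O[C@H](CC([Se]c3ccccc3)C(C)(C)O)C1=CC(=O)c2c(O)ccc(O)c2C1=O | intermediate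
5 | CNP0265539.1, (1R,2E)-1-(5,8-dihydroxy-1,4-dioxo-1,4-dihydronaphthalen-2-yl)-4-hydroxy-4-methylpent-2-en-1-yl (2R)-2-methylbutanoate | CC[C@@H](C)C(=O)O[C@H](/C=C/C(C)(C)O)C1=CC(=O)c2c(O)ccc(O)c2C1=O | target

**Summary**

Total step count: 2. Longest linear sequence: 2 steps (1 → 3 → 5).

Steps most likely to fail: the route has only two steps, so both are listed, the riskier first.

Step 2 (the proposed new step). Selenium may leave the cycle as PhSeO2H, the oxidised selenide may be displaced by a neighbouring oxygen instead of eliminating, or the N–F salt may attack the naphthazarin. The fallback uses known chemistry with a different mechanism; it sets out from 3 and comes back at 5. A Schenck ene reaction of 3 with singlet oxygen (O2, 3,7-bis(dimethylamino)phenothiazin-5-ium chloride (methylene blue, 2 mol%), 660 nm LED where only the sensitiser absorbs, MeCN, 0 °C) gives the tertiary allylic hydroperoxide (1R,2E)-1-(5,8-dihydroxy-1,4-dioxo-1,4-dihydronaphthalen-2-yl)-4-hydroperoxy-4-methylpent-2-en-1-yl (2R)-2-methylbutanoate F1. It forms beside a similar amount of its regioisomer, the by-product (1R)-1-(5,8-dihydroxy-1,4-dioxo-1,4-dihydronaphthalen-2-yl)-3-hydroperoxy-4-methylpent-4-en-1-yl (2R)-2-methylbutanoate F2, which is removed on silica gel. F1 is then reduced with Me2S (5 equiv, CH2Cl2/MeOH, 0 to 20 °C; a phosphine is avoided because it adds to the quinone) to give 5. The cost is regiochemistry: roughly half of the material is lost as F2.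

Step 1. The yield may be modest (N-acylurea formation, base sensitivity of shikonin), and any loss of the α-centre of the acid would give an inseparable epimeric ester. The fallback is a two-stage acyl transfer through an isolated acyl donor; it sets out from 2 and comes back at 3. 2 is first dehydrated with N,N'-dicyclohexylcarbodiimide (0.5 equiv, CH2Cl2, 0 °C, urea filtered off) to (2R)-2-methylbutanoic anhydride F3. F3 is isolated and then transfers one acyl group to 1 (F3 1.5 equiv, 4-(dimethylamino)pyridine 5 mol%, CH2Cl2, 0 °C), so that shikonin never meets the carbodiimide; the acid released from F3 is recovered.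

**Further compounds**

F1 | step 2 | (1R,2E)-1-(5,8-dihydroxy-1,4-dioxo-1,4-dihydronaphthalen-2-yl)-4-hydroperoxy-4-methylpent-2-en-1-yl (2R)-2-methylbutanoate | CC[C@@H](C)C(=O)O[C@H](/C=C/C(C)(C)OO)C1=CC(=O)c2c(O)ccc(O)c2C1=O
F2 | step 2 | (1R)-1-(5,8-dihydroxy-1,4-dioxo-1,4-dihydronaphthalen-2-yl)-3-hydroperoxy-4-methylpent-4-en-1-yl (2R)-2-methylbutanoate, by-product, both epimers at C3' | CC[C@@H](C)C(=O)O[C@H](CC(OO)C(C)=C)C1=CC(=O)c2c(O)ccc(O)c2C1=O
F3 | step 1 | (2R)-2-methylbutanoic anhydride | CC[C@@H](C)C(=O)OC(=O)[C@H](C)CC
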